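**Retrosynthetic overview**

1. Hippolide E ⇐ its bis-silyl ether ⇐ opening of the furan-2(5H)-one ring (O1, C2, C3, C4, C5; the only ring of the target) at C3=C4, giving an acyclic (R)-α-ketol C5(OH)–C4(=O)–CH2OSi and the two-carbon reagent Ph3P=C=C=O, which supplies C2 and C3.
2. Enabling feature: ring oxygen O1 and ring carbon C4 (the carbon carrying the hydroxymethyl group) are 1,2-related through the stereocentre C5, so the open form is an acyloin; an ylide carbon (C3) anchored on O1 through C2 lies five atoms from the C4 carbonyl and closes the lactone by olefination.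
3. α-Ketol ⇐ 4-alkyl-2,2-dimethyl-1,3-dioxan-5-one: a temporary 1,3-dioxane ring (dihydroxyacetone acetonide, absent from the target) carries the RAMP hydrazone that sets C5 while the C5–CH2 bond is made, and is then hydrolysed away.
4. Allylic bromide for that alkylation ⇐ E-enoate ⇐ Wittig reaction of an α-silyloxy ketone (fixes the C(CH2OH)=CH geometry) ⇐ (2E,6E)-farnesyl bromide + silyloxyacetone hydrazone.
5. Ring order: the temporary dioxane ring is bought in and opened in step 8; the furanone ring is then formed in step 10.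

Key step: step 10

Assumption: the RAMP azaenolate of the dioxanone is alkylated with the facial sense established for SAMP/RAMP hydrazone alkylations (SAMP giving the S-configured 4-alkyl dioxanone), so RAMP should deliver the R centre required.

**Route**

Step 1
Reactants: 1 1-[(tert-butyldimethylsilyl)oxy]propan-2-one; 2 1,1-dimethylhydrazine
Product: 3 (E)-1-[(tert-butyldimethylsilyl)oxy]propan-2-one N,N-dimethylhydrazone
Conditions: 2 (3 equiv), AcOH (cat.), EtOH, 60 °C
Reagents that add atoms: none
Why: Hydrazone condensation, in which the dimethylamino group should settle anti to the bulkier silyloxymethyl arm (E) and therefore syn to the methyl group that is to be metalated.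

Step 2
Reactants: 3 (E)-1-[(tert-butyldimethylsilyl)oxy]propan-2-one N,N-dimethylhydrazone; 4 (2E,6E)-farnesyl bromide
Product: 7 (5E,9E)-1-[(tert-butyldimethylsilyl)oxy]-6,10,14-trimethylpentadeca-5,9,13-trien-2-one, via lithium azaenolate 5 (not isolated), via alkylated dimethylhydrazone 6 (not isolated)
Conditions: LiN(i-Pr)2, THF, −78 to 0 °C; 4, −78 °C to rt; then sat. aq. oxalic acid, Et2O, rt
Reagents that add atoms: water, O
Why: Corey–Enders hydrazone alkylation, in which LiN(i-Pr)2 should remove a proton from the less substituted methyl carbon syn to the dimethylamino group, the azaenolate displaces the primary allylic bromide by SN2 without touching the 2E alkene, and two-phase oxalic acid hydrolysis returns the ketone.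

Step 3
Reactants: 7 (5E,9E)-1-[(tert-butyldimethylsilyl)oxy]-6,10,14-trimethylpentadeca-5,9,13-trien-2-one; 8 ethyl (triphenylphosphoranylidene)acetate
Product: 9 ethyl (2E,6E,10E)-3-{[(tert-butyldimethylsilyl)oxy]methyl}-7,11,15-trimethylhexadeca-2,6,10,14-tetraenoate
Conditions: 8 (2 equiv), toluene, 110 °C
Reagents that add atoms: none
Why: Wittig olefination of an α-oxygenated ketone with a stabilised ylide, which is expected to place the ester trans to the oxygenated arm (the pattern known from 4-oxygenated 3-methylbut-2-enoates) and so give the 2E alkene with the long chain cis to C1.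

Step 4
Reactants: 9 ethyl (2E,6E,10E)-3-{[(tert-butyldimethylsilyl)oxy]methyl}-7,11,15-trimethylhexadeca-2,6,10,14-tetraenoate
Product: 10 (2E,6E,10E)-3-{[(tert-butyldimethylsilyl)oxy]methyl}-7,11,15-trimethylhexadeca-2,6,10,14-tetraen-1-ol
Conditions: i-Bu2AlH (2.5 equiv), CH2Cl2, −78 °C; aq. potassium sodium tartrate work-up
Reagents that add atoms: none
Why: 1,2-Reduction of the enoate by i-Bu2AlH should give the allylic alcohol without touching the alkenes or the silyl ether.

Step 5
Reactants: 10 (2E,6E,10E)-3-{[(tert-butyldimethylsilyl)oxy]methyl}-7,11,15-trimethylhexadeca-2,6,10,14-tetraen-1-ol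
Product: 11 (2E,6E,10E)-1-bromo-3-{[(tert-butyldimethylsilyl)oxy]methyl}-7,11,15-trimethylhexadeca-2,6,10,14-tetraene
Conditions: PPh3, CBr4, CH2Cl2, 0 °C
Reagents that add atoms: carbon tetrabromide, BrC(Br)(Br)Br
Why: Appel reaction, an SN2 displacement of the oxyphosphonium group at the primary allylic carbon that should proceed without allylic transposition under conditions mild enough for the silyl ether.

Step 6
Reactants: 12 2,2-dimethyl-1,3-dioxan-5-one; 13 (R)-1-amino-2-(methoxymethyl)pyrrolidine (RAMP)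
Product: 14 (R)-N-(2,2-dimethyl-1,3-dioxan-5-ylidene)-2-(methoxymethyl)pyrrolidin-1-amine
Conditions: toluene, 4 Å molecular sieves, 60 °C
Reagents that add atoms: none
Why: Hydrazone condensation of the symmetrical ketone with the chiral hydrazine, the standard entry to Enders dioxanone chemistry.

Step 7
Reactants: 14 (R)-N-(2,2-dimethyl-1,3-dioxan-5-ylidene)-2-(methoxymethyl)pyrrolidin-1-amine; 11 (2E,6E,10E)-1-bromo-3-{[(tert-butyldimethylsilyl)oxy]methyl}-7,11,15-trimethylhexadeca-2,6,10,14-tetraene
Product: 16 (R)-N-{(4R,5Z)-4-[(2E,6E,10E)-3-{[(tert-butyldimethylsilyl)oxy]methyl}-7,11,15-trimethylhexadeca-2,6,10,14-tetraen-1-yl]-2,2-dimethyl-1,3-dioxan-5-ylidene}-2-(methoxymethyl)pyrrolidin-1-amine, via lithium azaenolate 15 (not isolated)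
Conditions: t-BuLi (1.1 equiv), THF, −78 °C, 2 h; then 11, −100 °C to rt
Reagents that add atoms: none
Why: Enders RAMP-hydrazone alkylation, in which the ring-fixed, methoxy-chelated lithium azaenolate should be alkylated by the primary allylic bromide (SN2) on the face dictated by the (R)-2-(methoxymethyl)pyrrolidine auxiliary, setting the dioxane C4 centre as R (C5 of the target).

Step 8
Reactants: 16 (R)-N-{(4R,5Z)-4-[(2E,6E,10E)-3-{[(tert-butyldimethylsilyl)oxy]methyl}-7,11,15-trimethylhexadeca-2,6,10,14-tetraen-1-yl]-2,2-dimethyl-1,3-dioxan-5-ylidene}-2-(methoxymethyl)pyrrolidin-1-amine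
Product: 18 (3R,5E,9E,13E)-1,3-dihydroxy-6-(hydroxymethyl)-10,14,18-trimethylnonadeca-5,9,13,17-tetraen-2-one, via dioxanone ketone 17 (not isolated)
Conditions: sat. aq. oxalic acid, Et2O, rt; organic phase concentrated; then aq. HCl (1 M), THF, rt
Reagents that add atoms: water, O
Why: Two-phase oxalic acid hydrolysis is the standard racemisation-free cleavage of these hydrazones and returns the auxiliary, and dilute aqueous acid should then hydrolyse the isopropylidene ketal together with the allylic silyl ether (ketal and silyl ether hydrolysis) while leaving the alkenes alone.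

Step 9
Reactants: 18 (3R,5E,9E,13E)-1,3-dihydroxy-6-(hydroxymethyl)-10,14,18-trimethylnonadeca-5,9,13,17-tetraen-2-one
Product: 19 (3R,5E,9E,13E)-1-[(tert-butyldimethylsilyl)oxy]-6-{[(tert-butyldimethylsilyl)oxy]methyl}-3-hydroxy-10,14,18-trimethylnonadeca-5,9,13,17-tetraen-2-one
Conditions: TBSCl (2.1 equiv), imidazole, CH2Cl2, −20 to 0 °C
Reagents that add atoms: tert-butyldimethylsilyl chloride, CC(C)(C)[Si](C)(C)Cl
Why: Selective silylation, since the two primary hydroxyls should react much faster with the bulky silyl chloride than the secondary, hydrogen-bonded α-ketol hydroxyl, leaving only the C3 hydroxyl free.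

Step 10
Reactants: 19 (3R,5E,9E,13E)-1-[(tert-butyldimethylsilyl)oxy]-6-{[(tert-butyldimethylsilyl)oxy]methyl}-3-hydroxy-10,14,18-trimethylnonadeca-5,9,13,17-tetraen-2-one; 20 (triphenylphosphoranylidene)ketene
Product: 22 (5R)-4-{[(tert-butyldimethylsilyl)oxy]methyl}-5-[(2E,6E,10E)-3-{[(tert-butyldimethylsilyl)oxy]methyl}-7,11,15-trimethylhexadeca-2,6,10,14-tetraen-1-yl]furan-2(5H)-one, via phosphoranylidene acetate 21 (not isolated)
Conditions: 20 (1.3 equiv), toluene, 90 °C
Reagents that add atoms: none
Why: The free secondary hydroxyl adds across the C=C of the cumulated ylide to give the stabilised phosphoranylidene acetate 21, whose ylide carbon then attacks the adjacent ketone and, through the oxaphosphetane and loss of Ph3PO, forms the C3=C4 bond (domino O-acylation/intramolecular Wittig olefination). The closest known reaction type is the Bestmann butenolide synthesis from α-hydroxy ketones and (triphenylphosphoranylidene)ketene. The one ring formed, the furanone, closes in a 5-exo-trig mode (ylide carbon onto the exocyclic C=O), and the new double bond is necessarily cis within the five-membered ring. No stereocentre is created: C5 (R) comes from step 7 and should be kept because the medium is neutral and aprotic and the ylide intermediates are only weakly basic. The selectivity needed is site selectivity of acylation and of olefination: both primary hydroxyls are silylated so that only the C5 oxygen can carry the ylide, and only the C4 ketone lies five atoms from the ylide carbon, so ring closure should outrun any intermolecular Wittig reaction.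

Step 11
Reactants: 22 (5R)-4-{[(tert-butyldimethylsilyl)oxy]methyl}-5-[(2E,6E,10E)-3-{[(tert-butyldimethylsilyl)oxy]methyl}-7,11,15-trimethylhexadeca-2,6,10,14-tetraen-1-yl]furan-2(5H)-one
Product: 23 Hippolide E, (5R)-4-(hydroxymethyl)-5-[(2E,6E,10E)-3-(hydroxymethyl)-7,11,15-trimethylhexadeca-2,6,10,14-tetraen-1-yl]furan-2(5H)-one
Conditions: HF·pyridine, pyridine, THF, 0 °C to rt
Reagents that add atoms: none
Why: Fluoride-mediated desilylation under buffered, non-basic conditions should remove both primary silyl ethers without disturbing the base-sensitive γ-position of the butenolide or the alkenes.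

**Compound list**

1 | 1-[(tert-butyldimethylsilyl)oxy]propan-2-one | CC(=O)CO[Si](C)(C)C(C)(C)C | starting material
2 | 1,1-dimethylhydrazine | CN(C)N | starting material
3 | (E)-1-[(tert-butyldimethylsilyl)oxy]propan-2-one N,N-dimethylhydrazone | C/C(=N\N(C)C)CO[Si](C)(C)C(C)(C)C | intermediate
4 | (2E,6E)-farnesyl bromide | CC(C)=CCC/C(C)=C/CC/C(C)=C/CBr | starting material
5 | lithium azaenolate of 3 (metalated at the methyl carbon) | C=C(CO[Si](C)(C)C(C)(C)C)N([Li])N(C)C | intermediate
6 | (E)-N,N-dimethylhydrazone of ketone 7 | CC(C)=CCC/C(C)=C/CC/C(C)=C/CC/C(=N\N(C)C)CO[Si](C)(C)C(C)(C)C | intermediate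
7 | (5E,9E)-1-[(tert-butyldimethylsilyl)oxy]-6,10,14-trimethylpentadeca-5,9,13-trien-2-one | CC(C)=CCC/C(C)=C/CC/C(C)=C/CCC(=O)CO[Si](C)(C)C(C)(C)C | intermediate
8 | ethyl (triphenylphosphoranylidene)acetate | CCOC(=O)C=P(c1ccccc1)(c1ccccc1)c1ccccc1 | starting material
9 | ethyl (2E,6E,10E)-3-{[(tert-butyldimethylsilyl)oxy]methyl}-7,11,15-trimethylhexadeca-2,6,10,14-tetraenoate | CC(C)=CCC/C(C)=C/CC/C(C)=C/CC/C(=C\C(=O)OCC)CO[Si](C)(C)C(C)(C)C | intermediate
10 | (2E,6E,10E)-3-{[(tert-butyldimethylsilyl)oxy]methyl}-7,11,15-trimethylhexadeca-2,6,10,14-tetraen-1-ol | CC(C)=CCC/C(C)=C/CC/C(C)=C/CC/C(=C\CO)CO[Si](C)(C)C(C)(C)C | intermediate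
11 | (2E,6E,10E)-1-bromo-3-{[(tert-butyldimethylsilyl)oxy]methyl}-7,11,15-trimethylhexadeca-2,6,10,14-tetraene | CC(C)=CCC/C(C)=C/CC/C(C)=C/CC/C(=C\CBr)CO[Si](C)(C)C(C)(C)C | intermediate
12 | 2,2-dimethyl-1,3-dioxan-5-one | CC1(C)OCC(=O)CO1 | starting material
13 | (R)-1-amino-2-(methoxymethyl)pyrrolidine (RAMP) | COC[C@H]1CCCN1N | starting material
14 | (R)-N-(2,2-dimethyl-1,3-dioxan-5-ylidene)-2-(methoxymethyl)pyrrolidin-1-amine | COC[C@H]1CCCN1N=C1COC(C)(C)OC1 | intermediate
15 | lithium azaenolate of 14 | COC[C@H]1CCCN1N([Li])C1=COC(C)(C)OC1 | intermediate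
16 | (R)-N-{(4R,5Z)-4-[(2E,6E,10E)-3-{[(tert-butyldimethylsilyl)oxy]methyl}-7,11,15-trimethylhexadeca-2,6,10,14-tetraen-1-yl]-2,2-dimethyl-1,3-dioxan-5-ylidene}-2-(methoxymethyl)pyrrolidin-1-amine (C=N drawn Z, N–N syn to the alkylated carbon, as expected from the azaenolate; of no consequence) | CC(C)=CCC/C(C)=C/CC/C(C)=C/CC/C(=C\C[C@H]1OC(C)(C)OC/C1=N/N2CCC[C@@H]2COC)CO[Si](C)(C)C(C)(C)C | intermediate
17 | (4R)-4-[(2E,6E,10E)-3-{[(tert-butyldimethylsilyl)oxy]methyl}-7,11,15-trimethylhexadeca-2,6,10,14-tetraen-1-yl]-2,2-dimethyl-1,3-dioxan-5-one | CC(C)=CCC/C(C)=C/CC/C(C)=C/CC/C(=C\C[C@H]1OC(C)(C)OCC1=O)CO[Si](C)(C)C(C)(C)C | intermediate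
18 | (3R,5E,9E,13E)-1,3-dihydroxy-6-(hydroxymethyl)-10,14,18-trimethylnonadeca-5,9,13,17-tetraen-2-one | CC(C)=CCC/C(C)=C/CC/C(C)=C/CC/C(=C\C[C@@H](O)C(=O)CO)CO | intermediate
19 | (3R,5E,9E,13E)-1-[(tert-butyldimethylsilyl)oxy]-6-{[(tert-butyldimethylsilyl)oxy]methyl}-3-hydroxy-10,14,18-trimethylnonadeca-5,9,13,17-tetraen-2-one | CC(C)=CCC/C(C)=C/CC/C(C)=C/CC/C(=C\C[C@@H](O)C(=O)CO[Si](C)(C)C(C)(C)C)CO[Si](C)(C)C(C)(C)C | intermediate
20 | (triphenylphosphoranylidene)ketene | O=C=C=P(c1ccccc1)(c1ccccc1)c1ccccc1 | starting material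
21 | (3R,5E,9E,13E)-1-[(tert-butyldimethylsilyl)oxy]-6-{[(tert-butyldimethylsilyl)oxy]methyl}-10,14,18-trimethyl-2-oxononadeca-5,9,13,17-tetraen-3-yl (triphenylphosphoranylidene)acetate | CC(C)=CCC/C(C)=C/CC/C(C)=C/CC/C(=C\C[C@@H](OC(=O)C=P(c1ccccc1)(c1ccccc1)c1ccccc1)C(=O)CO[Si](C)(C)C(C)(C)C)CO[Si](C)(C)C(C)(C)C | intermediate
22 | (5R)-4-{[(tert-butyldimethylsilyl)oxy]methyl}-5-[(2E,6E,10E)-3-{[(tert-butyldimethylsilyl)oxy]methyl}-7,11,15-trimethylhexadeca-2,6,10,14-tetraen-1-yl]furan-2(5H)-one | CC(C)=CCC/C(C)=C/CC/C(C)=C/CC/C(=C\C[C@H]1OC(=O)C=C1CO[Si](C)(C)C(C)(C)C)CO[Si](C)(C)C(C)(C)C | intermediate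
23 | Hippolide E, (5R)-4-(hydroxymethyl)-5-[(2E,6E,10E)-3-(hydroxymethyl)-7,11,15-trimethylhexadeca-2,6,10,14-tetraen-1-yl]furan-2(5H)-one | CC(C)=CCC/C(C)=C/CC/C(C)=C/CC/C(=C\C[C@H]1OC(=O)C=C1CO)CO | target

**Summary**

Total step count: 11. Longest linear sequence: 10 steps (steps 1–5 and 7–11, from compound 1 to compound 23); step 6 is a one-step side branch.

Steps most likely to fail:

Step 10 (key step). Addition of the hindered, hydrogen-bonded secondary hydroxyl of 19 to the cumulated ylide may be slower than thermal enolisation or ketol transposition of the α-ketol, so that configuration at the future C5 is eroded before the ring closes. The fallback sets out from 19 and returns at 22. Compound 19 would be acylated at 0 °C with diethylphosphonoacetic acid (N,N′-dicyclohexylcarbodiimide, cat. 4-(dimethylamino)pyridine, CH2Cl2) to give the isolated phosphonoacetate, (3R,5E,9E,13E)-1-[(tert-butyldimethylsilyl)oxy]-6-{[(tert-butyldimethylsilyl)oxy]methyl}-10,14,18-trimethyl-2-oxononadeca-5,9,13,17-tetraen-3-yl (diethoxyphosphoryl)acetate F1. F1 would then be closed to 22 by an intramolecular Horner–Wadsworth–Emmons reaction under Masamune–Roush conditions (LiCl, i-Pr2NEt, MeCN, 0 °C). The same C3=C4 bond is formed, but acylation and olefination are separated and both run cold.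

Step 3. The ylide may discriminate poorly between the silyloxymethyl arm and the homofarnesyl arm of 7, giving alkene isomers that are hard to separate. The fallback sets out from 4 and returns at 9, and fixes the geometry by reagent-controlled enol triflation and stereoretentive cross-coupling. The dianion of ethyl acetoacetate (NaH, then n-BuLi, THF, 0 °C) would be alkylated at its terminal carbon with 4 to give ethyl (6E,10E)-7,11,15-trimethyl-3-oxohexadeca-6,10,14-trienoate F2. E-selective triflation (aq. Me4NOH, Tf2O, hexanes, 5 °C) would give ethyl (2E,6E,10E)-7,11,15-trimethyl-3-{[(trifluoromethyl)sulfonyl]oxy}hexadeca-2,6,10,14-tetraenoate F3. Stille coupling with (tributylstannyl)methanol (Pd(PPh3)4, LiCl, dioxane, 90 °C) should give, with retention, ethyl (2E,6E,10E)-3-(hydroxymethyl)-7,11,15-trimethylhexadeca-2,6,10,14-tetraenoate F4. Silylation (TBSCl, imidazole, CH2Cl2) returns to 9.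

Step 2. Metalation of 3 may occur at the silyloxymethylene carbon instead of the methyl group, or the silyl group may migrate within the azaenolate, so that the farnesyl unit ends up on the wrong carbon. The fallback sets out from 4 and returns at 7, and fixes the site of C–C bond formation unambiguously. The lithium enolate of N-methoxy-N-methylacetamide (LiN(i-Pr)2, THF, −78 °C) would be alkylated with 4 to give (4E,8E)-N-methoxy-N,5,9,13-tetramethyltetradeca-4,8,12-trienamide F5. Chloromethyllithium generated in situ (ICH2Cl, MeLi·LiBr, THF, −78 °C) would convert it into (5E,9E)-1-chloro-6,10,14-trimethylpentadeca-5,9,13-trien-2-one F6. Sodium formate in aqueous EtOH at 80 °C (substitution, then hydrolysis of the formate in situ) would give (5E,9E)-1-hydroxy-6,10,14-trimethylpentadeca-5,9,13-trien-2-one F7. Silylation (TBSCl, imidazole, CH2Cl2) returns to 7.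

**Further compounds**

F1 | step 10 | (3R,5E,9E,13E)-1-[(tert-butyldimethylsilyl)oxy]-6-{[(tert-butyldimethylsilyl)oxy]methyl}-10,14,18-trimethyl-2-oxononadeca-5,9,13,17-tetraen-3-yl (diethoxyphosphoryl)acetate | CC(C)=CCC/C(C)=C/CC/C(C)=C/CC/C(=C\C[C@@H](OC(=O)CP(=O)(OCC)OCC)C(=O)CO[Si](C)(C)C(C)(C)C)CO[Si](C)(C)C(C)(C)C
F2 | step 3 | ethyl (6E,10E)-7,11,15-trimethyl-3-oxohexadeca-6,10,14-trienoate | CC(C)=CCC/C(C)=C/CC/C(C)=C/CCC(=O)CC(=O)OCC
F3 | step 3 | ethyl (2E,6E,10E)-7,11,15-trimethyl-3-{[(trifluoromethyl)sulfonyl]oxy}hexadeca-2,6,10,14-tetraenoate | CC(C)=CCC/C(C)=C/CC/C(C)=C/CC/C(=C\C(=O)OCC)OS(=O)(=O)C(F)(F)F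
F4 | step 3 | ethyl (2E,6E,10E)-3-(hydroxymethyl)-7,11,15-trimethylhexadeca-2,6,10,14-tetraenoate | CC(C)=CCC/C(C)=C/CC/C(C)=C/CC/C(=C\C(=O)OCC)CO
F5 | step 2 | (4E,8E)-N-methoxy-N,5,9,13-tetramethyltetradeca-4,8,12-trienamide | CC(C)=CCC/C(C)=C/CC/C(C)=C/CCC(=O)N(C)OC
F6 | step 2 | (5E,9E)-1-chloro-6,10,14-trimethylpentadeca-5,9,13-trien-2-one | CC(C)=CCC/C(C)=C/CC/C(C)=C/CCC(=O)CCl
F7 | step 2 | (5E,9E)-1-hydroxy-6,10,14-trimethylpentadeca-5,9,13-trien-2-one | CC(C)=CCC/C(C)=C/CC/C(C)=C/CCC(=O)CO
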